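**Retrosynthetic overview**
1. Target 24 ⇐ hydrolysis of the C5 ethyl enol ether of 23 ⇐ Pd-catalysed asymmetric dearomative C8-prenylation of the ring-opened chromanone lactone 20.
2. Pyranone ring (third ring) ⇐ quinine-catalysed oxa-Michael closure of ortho-tigloyl phenol 19; lactone ring (second ring, temporary) ⇐ iminium Friedel–Crafts/lactolisation of phenol 12 with hex-2-enal.
3. Carbocycle (first ring) ⇐ Ni(0)-catalysed two-carbon ring expansion of 3-ethoxycyclobutenone 10 with siloxyalkyne 9, which already carries the C10 chain (key step, new).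
4. Siloxyalkyne 9 ⇐ Kowalski 1,2-shift of ester 7 ⇐ Rh/BINAP conjugate isopropenylation of dienoate 5 ⇐ carbocupration of methyl propiolate.
5. Ring order: benzene ring → dihydrocoumarin → chromanone; the lactone is then opened and the benzene ring dearomatised.

Assumption: 1, 2, 6, 10, 13, 17 and 21 are taken as commercial; the sense of induction in steps 2, 5 and 9 is assigned from the usual catalyst models and is to be confirmed on the first batch (the antipodal ligand is used if it is reversed).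

**Step 1**
Reactants: 1 4-bromo-2-methylbut-1-ene; 2 methyl prop-2-ynoate
Product: 5 methyl (2E)-6-methylhepta-2,6-dienoate, via (3-methylbut-3-en-1-yl)magnesium bromide 3 (not isolated), via (2Z)-2-cuprio enoate 4 (not isolated)
Conditions: Mg, THF, 25 °C; CuBr·SMe2 (1.0 equiv), −40 °C; 2, −78 °C; aq. NH4Cl, −78 °C
Reagents that add atoms: none
Why: Grignard formation, then syn-carbocupration of the propiolate (organocopper conjugate addition) and protonation of the vinylcopper with retention give the 2E enoate.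

**Step 2**
Reactants: 5 methyl (2E)-6-methylhepta-2,6-dienoate; 6 potassium trifluoro(prop-1-en-2-yl)borate
Product: 7 methyl (3R)-6-methyl-3-(prop-1-en-2-yl)hept-6-enoate
Conditions: [Rh(cod)2]BF4 (3 mol %), (S)-BINAP (3.3 mol %), toluene/H2O 4:1, 100 °C
Reagents that add atoms: none
Why: Hayashi–Miyaura Rh/BINAP asymmetric 1,4-addition of an alkenyltrifluoroborate; with (S)-BINAP the enoate binds through its α-si face, so the isopropenyl group is delivered to give the 3R centre.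

**Step 3**
Reactants: 7 methyl (3R)-6-methyl-3-(prop-1-en-2-yl)hept-6-enoate
Product: 9 triisopropyl{[(4R)-7-methyl-4-(prop-1-en-2-yl)oct-7-en-1-yn-1-yl]oxy}silane, via lithium ynolate 8 (not isolated)
Conditions: CH2Br2, LiTMP, THF, −78 °C; LiHMDS then n-BuLi, −78 → 0 °C; i-Pr3SiCl, −78 → 25 °C
Reagents that add atoms: dibromomethane BrCBr; chlorotri(propan-2-yl)silane CC(C)[Si](Cl)(C(C)C)C(C)C
Why: Kowalski ester homologation: in the bromo-lithio enolate carbenoid the alkyl chain undergoes a 1,2-shift from the former carbonyl carbon to the carbenoid carbon to give the ynolate, which is O-silylated; the remote stereocentre is untouched.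

**Step 4**
Reactants: 9 triisopropyl{[(4R)-7-methyl-4-(prop-1-en-2-yl)oct-7-en-1-yn-1-yl]oxy}silane; 10 3-ethoxycyclobut-2-en-1-one
Product: 12 5-ethoxy-2-[(2R)-5-methyl-2-(prop-1-en-2-yl)hex-5-en-1-yl]-3-[(triisopropylsilyl)oxy]phenol, via cyclohexa-2,5-dien-1-one tautomer 11 (not isolated)
Conditions: Ni(cod)2 (10 mol %), PPh3 (20 mol %), toluene, 0 → 25 °C
Reagents that add atoms: none
Why: Proposed new method: Ni(0) inserts into the strained acyl–CH2 bond of the cyclobutenone to give a nickelacyclopentenone (η4-vinylketene complex), the polarised siloxyalkyne inserts with its nucleophilic alkyl-bearing carbon at the acyl carbon (Ni on the O-bearing carbon), and C–C reductive elimination gives the six-membered dienone, which tautomerises to the 1,3,5-trioxygenated arene with the C10 chain between OH and OTIPS; this is a stepwise organometallic two-carbon ring expansion, and the closest known reaction type is the Ni(0)-catalysed cyclobutenone–alkyne phenol synthesis, shown so far only for hydrocarbon alkynes.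

**Step 5**
Reactants: 12 5-ethoxy-2-[(2R)-5-methyl-2-(prop-1-en-2-yl)hex-5-en-1-yl]-3-[(triisopropylsilyl)oxy]phenol; 13 (2E)-hex-2-enal
Product: 15 (4S)-5-ethoxy-8-[(2R)-5-methyl-2-(prop-1-en-2-yl)hex-5-en-1-yl]-4-propyl-7-[(triisopropylsilyl)oxy]-3,4-dihydro-2H-chromen-2-one, via chroman-2-ol lactol 14 (not isolated)
Conditions: (R)-2-[diphenyl(trimethylsilyloxy)methyl]pyrrolidine (20 mol %), PhCO2H (20 mol %), toluene, 0 °C; then Ag2CO3/Celite, toluene, 80 °C
Reagents that add atoms: none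
Why: Iminium-catalysed asymmetric Friedel–Crafts conjugate addition of the ring carbon between OH and OEt (the other free position is shielded by OTIPS) with lactolisation; the arene adds anti to the CPh2OTMS group of the (R)-catalyst to set 4S, and Fétizon oxidation converts the lactol to the lactone without acid.

**Step 6**
Reactants: 15 (4S)-5-ethoxy-8-[(2R)-5-methyl-2-(prop-1-en-2-yl)hex-5-en-1-yl]-4-propyl-7-[(triisopropylsilyl)oxy]-3,4-dihydro-2H-chromen-2-one
Product: 16 (4S)-5-ethoxy-7-hydroxy-8-[(2R)-5-methyl-2-(prop-1-en-2-yl)hex-5-en-1-yl]-4-propyl-3,4-dihydro-2H-chromen-2-one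
Conditions: TBAF, AcOH, THF, 0 °C
Reagents that add atoms: none
Why: Fluoride cleavage of the aryl silyl ether, buffered with AcOH so the aryl lactone and the alkenes survive.

**Step 7**
Reactants: 16 (4S)-5-ethoxy-7-hydroxy-8-[(2R)-5-methyl-2-(prop-1-en-2-yl)hex-5-en-1-yl]-4-propyl-3,4-dihydro-2H-chromen-2-one; 17 (2E)-2-methylbut-2-enoyl chloride
Product: 19 (4S)-5-ethoxy-7-hydroxy-6-[(2E)-2-methylbut-2-enoyl]-8-[(2R)-5-methyl-2-(prop-1-en-2-yl)hex-5-en-1-yl]-4-propyl-3,4-dihydro-2H-chromen-2-one, via bromomagnesium phenolate 18 (not isolated)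
Conditions: EtMgBr (1.0 equiv), Et2O/toluene, 0 °C; 17, 0 → 25 °C
Reagents that add atoms: none
Why: Chelation-controlled ortho C-acylation of a bromomagnesium phenolate with an α,β-unsaturated acyl chloride (Sartori-type Friedel–Crafts acylation); no free Lewis or Brønsted acid is present, so the 1,1-disubstituted alkenes are not protonated, and only one ring position is free.

**Step 8**
Reactants: 19 (4S)-5-ethoxy-7-hydroxy-6-[(2E)-2-methylbut-2-enoyl]-8-[(2R)-5-methyl-2-(prop-1-en-2-yl)hex-5-en-1-yl]-4-propyl-3,4-dihydro-2H-chromen-2-one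
Product: 20 (4S,7S,8R)-5-ethoxy-7,8-dimethyl-10-[(2R)-5-methyl-2-(prop-1-en-2-yl)hex-5-en-1-yl]-4-propyl-3,4,7,8-tetrahydro-2H,6H-pyrano[3,2-g]chromene-2,6-dione
Conditions: (−)-quinine (20 mol %), chlorobenzene, 15 °C
Reagents that add atoms: none
Why: Quinine-catalysed enantioselective intramolecular oxa-Michael addition of an ortho-tigloyl phenol (as used in the calanolide/inophyllum series): the catalyst sets the O–CH centre (8R) and kinetic protonation of the enol gives the cis 7S methyl; only the one phenol OH is available, so the ring closes in one direction.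

**Step 9**
Reactants: 20 (4S,7S,8R)-5-ethoxy-7,8-dimethyl-10-[(2R)-5-methyl-2-(prop-1-en-2-yl)hex-5-en-1-yl]-4-propyl-3,4,7,8-tetrahydro-2H,6H-pyrano[3,2-g]chromene-2,6-dione; 21 1-chloro-3-methylbut-2-ene
Product: 23 (3S)-3-[(2R,3S,8R)-5-ethoxy-2,3-dimethyl-8-(3-methylbut-2-en-1-yl)-8-[(2R)-5-methyl-2-(prop-1-en-2-yl)hex-5-en-1-yl]-4,7-dioxo-3,4,7,8-tetrahydro-2H-chromen-6-yl]hexanoic acid, via ring-opened phenoxide carboxylate salt 22 (not isolated)
Conditions: n-Bu4NOH (2.1 equiv), THF/H2O, 0 °C; PhMe azeotrope; Pd2(dba)3·CHCl3 (2.5 mol %), (R,R)-DACH-phenyl Trost ligand (7.5 mol %), 21, CH2Cl2, −30 °C; cold 1 M HCl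
Reagents that add atoms: tetrabutylammonium hydroxide CCCC[N+](CCCC)(CCCC)CCCC.[OH-]
Why: Hydroxide opens the aryl lactone to the phenoxide/carboxylate, which cannot relactonise; Pd-catalysed asymmetric allylic dearomatisation (Tsuji–Trost with a Trost ligand) then C-prenylates the less hindered ortho carbon at the CH2 terminus of the prenyl unit, the ligand setting the quaternary centre as 8R, while O-prenylated material re-ionises under Pd.

**Step 10**
Reactants: 23 (3S)-3-[(2R,3S,8R)-5-ethoxy-2,3-dimethyl-8-(3-methylbut-2-en-1-yl)-8-[(2R)-5-methyl-2-(prop-1-en-2-yl)hex-5-en-1-yl]-4,7-dioxo-3,4,7,8-tetrahydro-2H-chromen-6-yl]hexanoic acid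
Product: 24 CNP0294320.1, (3S)-3-[(2R,3S,8R)-5-hydroxy-2,3-dimethyl-8-(3-methylbut-2-en-1-yl)-8-[(2R)-5-methyl-2-(prop-1-en-2-yl)hex-5-en-1-yl]-4,7-dioxo-3,4,7,8-tetrahydro-2H-chromen-6-yl]hexanoic acid
Conditions: LiOH, 1,4-dioxane/H2O, 60 °C; then 1 M HCl, 0 °C
Reagents that add atoms: lithium hydroxide [Li+].[OH-]
Why: Addition–elimination hydrolysis of the vinylogous ethyl ester, as in the last step of dearomatised acylphloroglucinol syntheses; the chelated enolate that forms is anionic, which disfavours enolisation at C3 of the chromanone, so the cis-dimethyl unit should be kept.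

**Compound list**
1 | 4-bromo-2-methylbut-1-ene | C=C(C)CCBr | starting material
2 | methyl prop-2-ynoate | C#CC(=O)OC | starting material
3 | (3-methylbut-3-en-1-yl)magnesium bromide | C=C(C)CC[Mg]Br | intermediate (not isolated)
4 | methyl (2Z)-2-cuprio-6-methylhepta-2,6-dienoate | C=C(C)CC/C=C(\[Cu])C(=O)OC | intermediate (not isolated)
5 | methyl (2E)-6-methylhepta-2,6-dienoate | C=C(C)CC/C=C/C(=O)OC | intermediate
6 | potassium trifluoro(prop-1-en-2-yl)borate | [K+].C=C(C)[B-](F)(F)F | starting material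
7 | methyl (3R)-6-methyl-3-(prop-1-en-2-yl)hept-6-enoate | C=C(C)CC[C@H](CC(=O)OC)C(=C)C | intermediate
8 | lithium (4R)-7-methyl-4-(prop-1-en-2-yl)oct-7-en-1-yn-1-olate | C=C(C)CC[C@H](CC#C[O-])C(=C)C.[Li+] | intermediate (not isolated)
9 | triisopropyl{[(4R)-7-methyl-4-(prop-1-en-2-yl)oct-7-en-1-yn-1-yl]oxy}silane | C=C(C)CC[C@H](CC#CO[Si](C(C)C)(C(C)C)C(C)C)C(=C)C | intermediate
10 | 3-ethoxycyclobut-2-en-1-one | CCOC1=CC(=O)C1 | starting material
11 | 5-ethoxy-2-[(2R)-5-methyl-2-(prop-1-en-2-yl)hex-5-en-1-yl]-3-[(triisopropylsilyl)oxy]cyclohexa-2,5-dien-1-one | C=C(C)CC[C@H](CC1=C(O[Si](C(C)C)(C(C)C)C(C)C)CC(OCC)=CC1=O)C(=C)C | intermediate (not isolated)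
12 | 5-ethoxy-2-[(2R)-5-methyl-2-(prop-1-en-2-yl)hex-5-en-1-yl]-3-[(triisopropylsilyl)oxy]phenol | C=C(C)CC[C@H](Cc1c(O)cc(OCC)cc1O[Si](C(C)C)(C(C)C)C(C)C)C(=C)C | intermediate
13 | (2E)-hex-2-enal | CCC/C=C/C=O | starting material
14 | (4S)-5-ethoxy-8-[(2R)-5-methyl-2-(prop-1-en-2-yl)hex-5-en-1-yl]-4-propyl-7-[(triisopropylsilyl)oxy]-3,4-dihydro-2H-chromen-2-ol (both anomers) | C=C(C)CC[C@H](Cc1c(O[Si](C(C)C)(C(C)C)C(C)C)cc(OCC)c2c1OC(O)C[C@@H]2CCC)C(=C)C | intermediate (not isolated)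
15 | (4S)-5-ethoxy-8-[(2R)-5-methyl-2-(prop-1-en-2-yl)hex-5-en-1-yl]-4-propyl-7-[(triisopropylsilyl)oxy]-3,4-dihydro-2H-chromen-2-one | C=C(C)CC[C@H](Cc1c(O[Si](C(C)C)(C(C)C)C(C)C)cc(OCC)c2c1OC(=O)C[C@@H]2CCC)C(=C)C | intermediate
16 | (4S)-5-ethoxy-7-hydroxy-8-[(2R)-5-methyl-2-(prop-1-en-2-yl)hex-5-en-1-yl]-4-propyl-3,4-dihydro-2H-chromen-2-one | C=C(C)CC[C@H](Cc1c(O)cc(OCC)c2c1OC(=O)C[C@@H]2CCC)C(=C)C | intermediate
17 | (2E)-2-methylbut-2-enoyl chloride (tigloyl chloride) | C/C=C(\C)C(Cl)=O | starting material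
18 | bromomagnesium phenolate of 16 | C=C(C)CC[C@H](Cc1c(O[Mg]Br)cc(OCC)c2c1OC(=O)C[C@@H]2CCC)C(=C)C | intermediate (not isolated)
19 | (4S)-5-ethoxy-7-hydroxy-6-[(2E)-2-methylbut-2-enoyl]-8-[(2R)-5-methyl-2-(prop-1-en-2-yl)hex-5-en-1-yl]-4-propyl-3,4-dihydro-2H-chromen-2-one | C=C(C)CC[C@H](Cc1c(O)c(C(=O)/C(C)=C/C)c(OCC)c2c1OC(=O)C[C@@H]2CCC)C(=C)C | intermediate
20 | (4S,7S,8R)-5-ethoxy-7,8-dimethyl-10-[(2R)-5-methyl-2-(prop-1-en-2-yl)hex-5-en-1-yl]-4-propyl-3,4,7,8-tetrahydro-2H,6H-pyrano[3,2-g]chromene-2,6-dione (dihydrocoumarin fused linearly to a cis-2,3-dimethylchroman-4-one) | C=C(C)CC[C@H](Cc1c2O[C@H](C)[C@H](C)C(=O)c2c(OCC)c2c1OC(=O)C[C@@H]2CCC)C(=C)C | intermediate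
21 | 1-chloro-3-methylbut-2-ene (prenyl chloride) | CC(C)=CCCl | starting material
22 | bis(tetrabutylammonium) (3S)-3-[(2R,3S)-5-ethoxy-2,3-dimethyl-8-[(2R)-5-methyl-2-(prop-1-en-2-yl)hex-5-en-1-yl]-7-oxido-4-oxo-3,4-dihydro-2H-chromen-6-yl]hexanoate | C=C(C)CC[C@H](Cc1c2O[C@H](C)[C@H](C)C(=O)c2c(OCC)c([C@@H](CCC)CC(=O)[O-])c1[O-])C(=C)C.CCCC[N+](CCCC)(CCCC)CCCC.CCCC[N+](CCCC)(CCCC)CCCC | intermediate (not isolated)
23 | (3S)-3-[(2R,3S,8R)-5-ethoxy-2,3-dimethyl-8-(3-methylbut-2-en-1-yl)-8-[(2R)-5-methyl-2-(prop-1-en-2-yl)hex-5-en-1-yl]-4,7-dioxo-3,4,7,8-tetrahydro-2H-chromen-6-yl]hexanoic acid | C=C(C)CC[C@H](C[C@@]1(CC=C(C)C)C(=O)C([C@@H](CCC)CC(=O)O)=C(OCC)C2=C1O[C@H](C)[C@H](C)C2=O)C(=C)C | intermediate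
24 | CNP0294320.1, (3S)-3-[(2R,3S,8R)-5-hydroxy-2,3-dimethyl-8-(3-methylbut-2-en-1-yl)-8-[(2R)-5-methyl-2-(prop-1-en-2-yl)hex-5-en-1-yl]-4,7-dioxo-3,4,7,8-tetrahydro-2H-chromen-6-yl]hexanoic acid | C=C(C)CC[C@H](C[C@@]1(CC=C(C)C)C(=O)C([C@@H](CCC)CC(=O)O)=C(O)C2=C1O[C@H](C)[C@H](C)C2=O)C(=C)C | target

**Totals**
Total steps: 10. Longest linear sequence: 10 (steps 1–10; the other starting materials enter one at a time).

**Steps most likely to fail, with fallbacks**

Step 4 (the new step). Risks are the regiochemistry of siloxyalkyne insertion and alkyne oligomerisation at nickel. The fallback uses known chemistry, the thermal Danheiser benzannulation, and sets out from 9 and 10 and comes back at 12. Heating 9 with 10 in toluene (80 → 110 °C) opens the cyclobutenone to the vinylketene 3-ethoxybuta-1,3-dien-1-one F1. Its [2+2] cycloaddition with 9 gives 4-(1-ethoxyethenyl)-2-[(2R)-5-methyl-2-(prop-1-en-2-yl)hex-5-en-1-yl]-3-[(triisopropylsilyl)oxy]cyclobut-2-en-1-one F2. This opens to the dienylketene 5-ethoxy-2-[(2R)-5-methyl-2-(prop-1-en-2-yl)hex-5-en-1-yl]-3-[(triisopropylsilyl)oxy]hexa-1,3,5-trien-1-one F3, which closes to 5-ethoxy-2-[(2R)-5-methyl-2-(prop-1-en-2-yl)hex-5-en-1-yl]-3-[(triisopropylsilyl)oxy]cyclohexa-2,4-dien-1-one F4 and tautomerises to 12.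

Step 7. Risks are O-acylation in place of C-acylation and premature racemic ring closure of the magnesium chelate. The fallback builds the acyl group in three neutral or basic operations; it sets out from 16 and comes back at 19. Magnesium-mediated ortho-formylation (MgCl2, Et3N, paraformaldehyde, MeCN, 80 °C) gives (4S)-5-ethoxy-7-hydroxy-8-[(2R)-5-methyl-2-(prop-1-en-2-yl)hex-5-en-1-yl]-2-oxo-4-propyl-3,4-dihydro-2H-chromene-6-carbaldehyde F5. Aldehyde-selective Nozaki–Hiyama–Kishi coupling with (E)-2-iodobut-2-ene (CrCl2, cat. NiCl2, DMF) gives (4S)-5-ethoxy-7-hydroxy-6-[(2E)-1-hydroxy-2-methylbut-2-en-1-yl]-8-[(2R)-5-methyl-2-(prop-1-en-2-yl)hex-5-en-1-yl]-4-propyl-3,4-dihydro-2H-chromen-2-one F6, which tolerates the lactone. MnO2 oxidation in CH2Cl2 then gives 19.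

Step 9. The risk is insufficient ligand control at C8 (the four existing stereocentres are remote) and competing alkylation at C6; this reaction type is known for naphthols and substituted phenols but untested on this scaffold. The fallback gives up catalyst control for an uncatalysed alkylative dearomatisation with separation; it sets out from 20 and 21 and comes back at 23. Aqueous KOH (3 equiv, 0 °C) opens the lactone, and 21 with NaI (0 °C → 25 °C) C-prenylates the phenoxide as in classical lupulone-type dearomatisations. This gives 23 together with its C8 epimer (3S)-3-[(2R,3S,8S)-5-ethoxy-2,3-dimethyl-8-(3-methylbut-2-en-1-yl)-8-[(2R)-5-methyl-2-(prop-1-en-2-yl)hex-5-en-1-yl]-4,7-dioxo-3,4,7,8-tetrahydro-2H-chromen-6-yl]hexanoic acid F7 in roughly equal amounts; the two are separated by preparative HPLC and 23 goes on to step 10.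

**Further compounds**
F1 | step 4 | 3-ethoxybuta-1,3-dien-1-one | C=C(OCC)C=C=O
F2 | step 4 | 4-(1-ethoxyethenyl)-2-[(2R)-5-methyl-2-(prop-1-en-2-yl)hex-5-en-1-yl]-3-[(triisopropylsilyl)oxy]cyclobut-2-en-1-one | C=C(C)CC[C@H](CC1=C(O[Si](C(C)C)(C(C)C)C(C)C)C(C(OCC)=C)C1=O)C(=C)C
F3 | step 4 | 5-ethoxy-2-[(2R)-5-methyl-2-(prop-1-en-2-yl)hex-5-en-1-yl]-3-[(triisopropylsilyl)oxy]hexa-1,3,5-trien-1-one | C=C(C)CC[C@H](CC(=C=O)C(O[Si](C(C)C)(C(C)C)C(C)C)=CC(OCC)=C)C(=C)C
F4 | step 4 | 5-ethoxy-2-[(2R)-5-methyl-2-(prop-1-en-2-yl)hex-5-en-1-yl]-3-[(triisopropylsilyl)oxy]cyclohexa-2,4-dien-1-one | C=C(C)CC[C@H](CC1=C(O[Si](C(C)C)(C(C)C)C(C)C)C=C(OCC)CC1=O)C(=C)C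
F5 | step 7 | (4S)-5-ethoxy-7-hydroxy-8-[(2R)-5-methyl-2-(prop-1-en-2-yl)hex-5-en-1-yl]-2-oxo-4-propyl-3,4-dihydro-2H-chromene-6-carbaldehyde | C=C(C)CC[C@H](Cc1c(O)c(C=O)c(OCC)c2c1OC(=O)C[C@@H]2CCC)C(=C)C
F6 | step 7 | (4S)-5-ethoxy-7-hydroxy-6-[(2E)-1-hydroxy-2-methylbut-2-en-1-yl]-8-[(2R)-5-methyl-2-(prop-1-en-2-yl)hex-5-en-1-yl]-4-propyl-3,4-dihydro-2H-chromen-2-one (both carbinol epimers) | C=C(C)CC[C@H](Cc1c(O)c(C(O)/C(C)=C/C)c(OCC)c2c1OC(=O)C[C@@H]2CCC)C(=C)C
F7 | step 9 | (3S)-3-[(2R,3S,8S)-5-ethoxy-2,3-dimethyl-8-(3-methylbut-2-en-1-yl)-8-[(2R)-5-methyl-2-(prop-1-en-2-yl)hex-5-en-1-yl]-4,7-dioxo-3,4,7,8-tetrahydro-2H-chromen-6-yl]hexanoic acid | C=C(C)CC[C@H](C[C@]1(CC=C(C)C)C(=O)C([C@@H](CCC)CC(=O)O)=C(OCC)C2=C1O[C@H](C)[C@H](C)C2=O)C(=C)C
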